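**Retrosynthetic overview**

- The target, 8-butanoyloxy-3,5-dihydroxy-7-methoxyflavone, is traced back through its 5-O-benzyl ether to a flavan-3,4-diol; double oxidation and enolisation of C2-H regenerate the 3-hydroxy-4-pyranone.
- The strategy rests on C3 (bearing OH) and C4 (the carbonyl carbon) of ring C, two adjacent oxygen-bearing carbons. The C3–C4 bond is cut reductively into two aldehyde carbons tethered through O1–C2 (SmI2 pinacol).
- The dialdehyde comes from an O1–C2 ether bond (Mitsunobu of a salicylaldehyde with mono-silylated styrene glycol), then desilylation and oxidation.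
- The salicylaldehyde (2-OH, 3-butanoyloxy, 4-OMe, 6-OBn) comes from 3,4,5-trimethoxyphenol by ortho-formylation, chelation-controlled BCl3 demethylation, and a cyclic orthobutyrate that masks the 2,3-catechol during 6-O-benzylation and then opens to the 3-butanoate.
- Ring order: rings A and B are bought; ring C is the only ring formed, closed in the key step and aromatised in the step after it.

Key step: step 9

Remark: the target has no stereocentre; every chiral intermediate is racemic, and a SMILES showing one enantiomer stands for the racemate.

**Step 1**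
Reactants: 1 3,4,5-trimethoxyphenol
Product: 2 6-hydroxy-2,3,4-trimethoxybenzaldehyde
Conditions: MgCl2, Et3N, (CH2O)n, MeCN, reflux; aq. HCl work-up
Reagents that add atoms: paraformaldehyde (formaldehyde unit) C=O
Why: Magnesium-mediated ortho-formylation of a phenol (Casnati–Skattebøl type) delivers the formyl group only next to the phenoxide oxygen, and the two ortho positions of 1 are equivalent, so a single salicylaldehyde is expected.

**Step 2**
Reactants: 2 6-hydroxy-2,3,4-trimethoxybenzaldehyde
Product: 3 2,3,6-trihydroxy-4-methoxybenzaldehyde
Conditions: BCl3 (excess), CH2Cl2, −78 °C to rt, argon; ice/aq. HCl work-up; used directly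
Reagents that add atoms: none
Why: Chelation-controlled Lewis-acid ether cleavage should remove first the twisted 2-OMe next to the carbonyl and then the adjacent 3-OMe through the 2-O–boron chelate; the resulting cyclic catechol chloroborate stops the reaction before the in-plane 4-OMe, the pattern established for 2,3,4-trimethoxybenzaldehyde.

**Step 3**
Reactants: 3 2,3,6-trihydroxy-4-methoxybenzaldehyde; 4 triethyl orthobutyrate
Product: 5 2-ethoxy-5-hydroxy-7-methoxy-2-propyl-1,3-benzodioxole-4-carbaldehyde (racemic at the orthoester carbon)
Conditions: PrC(OEt)3, cat. PPTS, toluene, 110 °C, EtOH distilled off, argon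
Reagents that add atoms: none
Why: Transorthoesterification closes a five-membered 2-alkoxy-1,3-benzodioxole only across the 2,3-catechol, leaving the 6-hydroxyl (hydrogen-bonded to the formyl group) free; the new orthoester centre forms without control and is destroyed in step 4.

**Step 4**
Reactants: 5 2-ethoxy-5-hydroxy-7-methoxy-2-propyl-1,3-benzodioxole-4-carbaldehyde
Product: 7 6-(benzyloxy)-3-(butanoyloxy)-2-hydroxy-4-methoxybenzaldehyde, via benzylated orthoester 6 (not isolated)
Conditions: BnBr, K2CO3, DMF, rt to 40 °C; then crude in AcOH/H2O/THF, rt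
Reagents that add atoms: benzyl bromide BrCc1ccccc1; water O
Why: Williamson etherification benzylates the only free phenol, and mild acid hydrolysis of the orthoester (via the dioxolenium ion and hemiorthoester) should expel the more acidic 2-oxygen, giving the 3-butanoate with the 2-hydroxyl hydrogen-bonded to the aldehyde; this is also the isomer favoured if acyl migration between the catechol oxygens equilibrates the pair.

**Step 5**
Reactants: 8 1-phenylethane-1,2-diol (racemic)
Product: 9 2-(tert-butyldimethylsilyloxy)-1-phenylethanol (racemic)
Conditions: TBSCl (1.05 equiv), imidazole, CH2Cl2, 0 °C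
Reagents that add atoms: tert-butyldimethylsilyl chloride CC(C)(C)[Si](C)(C)Cl
Why: Selective silylation of the primary over the secondary benzylic hydroxyl of a 1,2-diol is routine steric discrimination.

**Step 6**
Reactants: 7 6-(benzyloxy)-3-(butanoyloxy)-2-hydroxy-4-methoxybenzaldehyde; 9 2-(tert-butyldimethylsilyloxy)-1-phenylethanol
Product: 10 6-(benzyloxy)-3-(butanoyloxy)-2-[2-(tert-butyldimethylsilyloxy)-1-phenylethoxy]-4-methoxybenzaldehyde (racemic)
Conditions: PPh3, DIAD, THF, 0 °C to rt
Reagents that add atoms: none
Why: Mitsunobu etherification forms O1–C2 with the ortho-formyl phenol (acidic enough for the betaine) displacing the activated secondary benzylic carbinol with inversion under neutral conditions that spare the aryl butanoate; the benzylic centre comes from racemic 9, is uncontrolled and is erased in step 10.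

**Step 7**
Reactants: 10 the silyl ether from step 6
Product: 11 6-(benzyloxy)-3-(butanoyloxy)-2-(2-hydroxy-1-phenylethoxy)-4-methoxybenzaldehyde (racemic)
Conditions: HF·pyridine, THF/pyridine, 0 °C to rt
Reagents that add atoms: none
Why: Buffered fluoride desilylation cleaves the primary TBS ether without the basic fluoride that would attack the aryl ester, and leaves the benzyl ether and the aldehyde untouched.

**Step 8**
Reactants: 11 the primary alcohol from step 7
Product: 12 6-(benzyloxy)-3-(butanoyloxy)-4-methoxy-2-(2-oxo-1-phenylethoxy)benzaldehyde (racemic)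
Conditions: Dess–Martin periodinane, CH2Cl2, 0 °C to rt; used without chromatography
Reagents that add atoms: none
Why: Dess–Martin oxidation takes the primary alcohol to the aldehyde under mild, non-basic conditions, which limits enolisation of the sensitive α-aryloxy-α-phenyl aldehyde.

**Step 9**
Reactants: 12 the dialdehyde from step 8
Product: 13 5-(benzyloxy)-8-(butanoyloxy)-7-methoxyflavan-3,4-diol, 2,3-trans-3,4-cis (racemic; (2S,3R,4R) enantiomer drawn)
Conditions: SmI2 (0.1 M in THF, 2.2 equiv) added dropwise to 12 and t-BuOH (2.5 equiv), THF, −78 °C, argon; aq. NH4Cl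
Reagents that add atoms: none
Why: Divalent samarium transfers one electron to an aldehyde, most readily the aryl-conjugated one, and the samarium-bound C4 ketyl adds to the samarium-activated C3 carbonyl carbon (or couples with a second ketyl) before a second electron and protonation by t-BuOH deliver the diol; the closest known reaction type is the SmI2 pinacol cyclisation of 1,6-dialdehydes to cis-cyclohexane-1,2-diols. Ring C closes by C3–C4 bond formation in a 6-exo-trig mode. The 3,4-cis relationship should be set by the samarium bridge between the two oxygens, and the 2,3-trans relationship by the existing C2 centre, whose phenyl sits pseudo-equatorial while the peri 5-benzyloxy group pushes the C4–O bond pseudo-axial and so the C3–O bond equatorial. The step needs chemoselectivity for C–C coupling over a two-electron reduction of the α-aryloxy aldehyde that would expel the O1 aryloxide, and over simple reduction to the alcohols; the short O1–C2 tether that holds both carbonyls in one samarium chelate, the low temperature and the dropwise addition of SmI2 (never in excess) are meant to secure it. Diastereoselectivity is not critical, because C2, C3 and C4 all lose their configuration in step 10.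

**Step 10**
Reactants: 13 the flavan-3,4-diol from step 9
Product: 15 5-(benzyloxy)-8-(butanoyloxy)-3-hydroxy-7-methoxyflavone, via chroman-3,4-dione 14 (not isolated)
Conditions: (COCl)2, DMSO, CH2Cl2, −78 °C; then Et3N, −78 to 0 °C
Reagents that add atoms: none
Why: Swern oxidation converts both carbinols to the 1,2-dione without C–C cleavage, and the C2-H flanked by O1, phenyl and the C3 carbonyl is enolised by Et3N to the aromatic 3-hydroxy-4-pyranone, removing all three stereocentres.

**Step 11**
Reactants: 15 the 5-O-benzyl flavonol from step 10
Product: 16 8-(butanoyloxy)-3,5-dihydroxy-7-methoxyflavone (CNP0245153.0)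
Conditions: H2 (1 atm), 10% Pd/C, EtOAc, rt
Reagents that add atoms: none
Why: Catalytic hydrogenolysis cleaves the benzyl aryl ether, while the tetrasubstituted pyranone double bond and the aryl butanoate should be inert in a neutral, non-nucleophilic solvent.

**Compound list**

1 | 3,4,5-trimethoxyphenol | COc1cc(O)cc(OC)c1OC | starting material
2 | 6-hydroxy-2,3,4-trimethoxybenzaldehyde | COc1cc(O)c(C=O)c(OC)c1OC | intermediate
3 | 2,3,6-trihydroxy-4-methoxybenzaldehyde | COc1cc(O)c(C=O)c(O)c1O | intermediate
4 | triethyl orthobutyrate (1,1,1-triethoxybutane) | CCCC(OCC)(OCC)OCC | starting material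
5 | 2-ethoxy-5-hydroxy-7-methoxy-2-propyl-1,3-benzodioxole-4-carbaldehyde (racemic) | CCCC1(OCC)Oc2c(O1)c(OC)cc(O)c2C=O | intermediate
6 | 5-(benzyloxy)-2-ethoxy-7-methoxy-2-propyl-1,3-benzodioxole-4-carbaldehyde (racemic, not isolated) | CCCC1(OCC)Oc2c(O1)c(OC)cc(OCc3ccccc3)c2C=O | intermediate
7 | 6-(benzyloxy)-3-(butanoyloxy)-2-hydroxy-4-methoxybenzaldehyde | CCCC(=O)Oc1c(OC)cc(OCc2ccccc2)c(C=O)c1O | intermediate
8 | 1-phenylethane-1,2-diol (racemic, R enantiomer drawn) | OC[C@H](O)c1ccccc1 | starting material
9 | 2-(tert-butyldimethylsilyloxy)-1-phenylethanol (racemic, R enantiomer drawn) | O[C@H](c1ccccc1)CO[Si](C)(C)C(C)(C)C | intermediate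
10 | 6-(benzyloxy)-3-(butanoyloxy)-2-[2-(tert-butyldimethylsilyloxy)-1-phenylethoxy]-4-methoxybenzaldehyde (racemic, S enantiomer drawn) | CCCC(=O)Oc1c(OC)cc(OCc2ccccc2)c(C=O)c1O[C@@H](c1ccccc1)CO[Si](C)(C)C(C)(C)C | intermediate
11 | 6-(benzyloxy)-3-(butanoyloxy)-2-(2-hydroxy-1-phenylethoxy)-4-methoxybenzaldehyde (racemic, S enantiomer drawn) | CCCC(=O)Oc1c(OC)cc(OCc2ccccc2)c(C=O)c1O[C@@H](c1ccccc1)CO | intermediate
12 | 6-(benzyloxy)-3-(butanoyloxy)-4-methoxy-2-(2-oxo-1-phenylethoxy)benzaldehyde (racemic, S enantiomer drawn) | CCCC(=O)Oc1c(OC)cc(OCc2ccccc2)c(C=O)c1O[C@@H](c1ccccc1)C=O | intermediate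
13 | 5-(benzyloxy)-8-(butanoyloxy)-7-methoxyflavan-3,4-diol, 2,3-trans-3,4-cis (racemic, (2S,3R,4R) drawn) | CCCC(=O)Oc1c(OC)cc(OCc2ccccc2)c3c1O[C@@H](c1ccccc1)[C@H](O)[C@@H]3O | intermediate
14 | 5-(benzyloxy)-8-(butanoyloxy)-7-methoxy-2-phenylchroman-3,4-dione (racemic, not isolated) | CCCC(=O)Oc1c(OC)cc(OCc2ccccc2)c2c1O[C@@H](c1ccccc1)C(=O)C2=O | intermediate
15 | 5-(benzyloxy)-8-(butanoyloxy)-3-hydroxy-7-methoxyflavone | CCCC(=O)Oc1c(OC)cc(OCc2ccccc2)c2c(=O)c(O)c(-c3ccccc3)oc12 | intermediate
16 | 8-(butanoyloxy)-3,5-dihydroxy-7-methoxyflavone | CCCC(=O)Oc1c(OC)cc(O)c2c(=O)c(O)c(-c3ccccc3)oc12 | target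

**Step count and risks**

Total step count: 11. Longest linear sequence: 10 (steps 1–4 and 6–11); step 5 is a one-step side branch.

Steps most likely to fail:

1. Step 9. The aliphatic α-aryloxy aldehyde may take up two electrons and expel the O1 aryloxide, cutting the tether, or either aldehyde may simply be reduced to the alcohol before ring closure. Fallback: from dialdehyde 12, an N-heterocyclic carbene (thiazolium or triazolium precatalyst with Et3N in THF) should turn the aromatic aldehyde into an acyl anion equivalent at C4 that adds to the C3 aldehyde (intramolecular crossed benzoin). This forms the same C3–C4 bond without any reduction and gives trans-5-(benzyloxy)-8-(butanoyloxy)-3-hydroxy-7-methoxyflavanone F1. F1 has a single carbinol left to oxidise and would be taken through dione 14 under the conditions of step 10, rejoining the route at flavonol 15.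

2. Step 6. Displacement at the secondary benzylic carbinol by a phenol flanked on both sides may be slow, so that elimination of the activated alcohol or an acyl shift of the neighbouring butanoate before alkylation takes over. Fallback: alcohol 9 is converted with CBr4/PPh3 into (2-bromo-2-phenylethoxy)(tert-butyl)dimethylsilane F2, and phenol 7 is alkylated with F2 as its caesium phenoxide (Cs2CO3, DMF, rt to 50 °C). This is a direct Williamson displacement on a preformed benzylic bromide instead of a redox condensation, and it returns to the route at ether 10.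

3. Step 4. The orthoester may open toward the wrong oxygen, or hydrolysis may run on with loss of the butanoyl group, leaving a mixture of catechol and monoesters. Fallback: from triol 3, the catechol is tied up as a robust ketal with Ph2CCl2 (diphenyl ether, 170 °C) to give 5-hydroxy-7-methoxy-2,2-diphenyl-1,3-benzodioxole-4-carbaldehyde F3. Benzylation (BnBr, K2CO3, DMF) gives 5-(benzyloxy)-7-methoxy-2,2-diphenyl-1,3-benzodioxole-4-carbaldehyde F4. Hot aqueous AcOH releases 6-(benzyloxy)-2,3-dihydroxy-4-methoxybenzaldehyde F5. One equivalent of butyric anhydride with Et3N then acylates the 3-hydroxyl, the one not hydrogen-bonded to the aldehyde, and the route is rejoined at phenol 7.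

**Further compounds**

F1 | step 9 | trans-5-(benzyloxy)-8-(butanoyloxy)-3-hydroxy-7-methoxyflavanone (racemic, one enantiomer drawn) | CCCC(=O)Oc1c(OC)cc(OCc2ccccc2)c2c1O[C@@H](c1ccccc1)[C@H](O)C2=O
F2 | step 6 | (2-bromo-2-phenylethoxy)(tert-butyl)dimethylsilane (racemic, one enantiomer drawn) | Br[C@H](c1ccccc1)CO[Si](C)(C)C(C)(C)C
F3 | step 4 | 5-hydroxy-7-methoxy-2,2-diphenyl-1,3-benzodioxole-4-carbaldehyde | O=Cc1c(O)cc(OC)c2OC(c3ccccc3)(c3ccccc3)Oc12
F4 | step 4 | 5-(benzyloxy)-7-methoxy-2,2-diphenyl-1,3-benzodioxole-4-carbaldehyde | O=Cc1c(OCc3ccccc3)cc(OC)c2OC(c3ccccc3)(c4ccccc4)Oc12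
F5 | step 4 | 6-(benzyloxy)-2,3-dihydroxy-4-methoxybenzaldehyde | COc1cc(OCc2ccccc2)c(C=O)c(O)c1O
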